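**Retrosynthetic overview**

1. Target ⇒ cleavage of the C3–O acyl bond and of six O-benzyl groups: 5,7,3',4'-tetra-O-benzyl-(−)-epicatechin 24 plus 3,5-bis(benzyloxy)-4-methoxybenzoyl chloride 28.
2. Ring C ⇒ O1–C2 bond, closed by Mitsunobu displacement with inversion at C2 on the anti-configured phenol 20 (anti chain gives 2,3-cis).
3. Ring A ⇒ built on the chiral chain. It is a phloroglucinol with oxygens on C8a (O1), C5 and C7 and its only carbon substituent (C4) on C4a, the pattern that a vinylketene and a siloxyalkyne deliver. Benzannulation of ynol ether 12 with cyclobutenone 14 forms C4a–C8a, C5–C6 and C8–C8a.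
4. Ynol ether 12 ⇒ terminal alkyne 9 ⇒ epoxide 4 plus (trimethylsilyl)acetylide ⇒ Sharpless kinetic resolution of vinyl carbinol 2 (sets C2 and C3) ⇒ aldehyde 1.
5. Order of rings: ring B is bought with 1, ring A is formed in step 9, ring C in step 11.

Key step: step 9

Remark: flavan numbering (O1, C2, C3, C4, C4a, C5–C8, C8a; ring B atoms primed) is applied to the corresponding atoms of the open-chain intermediates, and the sense of the kinetic resolution in step 2 is taken from the empirical face-selection rule of the titanium–tartrate epoxidation.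

**Route**

Step 1
Reactants: 1 3,4-bis(benzyloxy)benzaldehyde
Product: 2 rac-1-[3,4-bis(benzyloxy)phenyl]prop-2-en-1-ol
Conditions: CH2=CHMgBr, THF, 0 °C; then H2O
Reagents that add atoms: vinylmagnesium bromide, C=C[Mg]Br
Why: Grignard 1,2-addition to the aldehyde should give the racemic aryl vinyl carbinol that step 2 resolves.

Step 2
Reactants: 2 rac-1-[3,4-bis(benzyloxy)phenyl]prop-2-en-1-ol
Product: 3 (S)-[3,4-bis(benzyloxy)phenyl][(2R)-oxiran-2-yl]methanol
Conditions: Ti(OiPr)4 (0.1 equiv), L-(+)-diisopropyl tartrate (0.15 equiv), t-BuOOH (0.45 equiv), 4 Å molecular sieves, CH2Cl2, −20 °C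
Reagents that add atoms: tert-butyl hydroperoxide, CC(C)(C)OO
Why: Sharpless kinetic resolution by titanium–tartrate epoxidation: with the L-(+)-tartrate the (R)-enantiomer of 2 should be epoxidised much faster than its antipode and on the alkene face that leads to the erythro (anti) epoxy alcohol, so the carbinol centre (future C2, S) is selected by the resolution, the oxirane centre (future C3, R) is set by reagent-controlled oxygen delivery, and the unreacted (S)-enantiomer of 2 is removed by chromatography.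

Step 3
Reactants: 3 (S)-[3,4-bis(benzyloxy)phenyl][(2R)-oxiran-2-yl]methanol
Product: 4 {(S)-[3,4-bis(benzyloxy)phenyl][(2R)-oxiran-2-yl]methoxy}triethylsilane
Conditions: Et3SiCl, imidazole, CH2Cl2, 0 °C
Reagents that add atoms: chlorotriethylsilane, CC[Si](Cl)(CC)CC
Why: Imidazole-promoted O-silylation protects the benzylic hydroxyl as the most labile of the three silyl ethers used, without touching the epoxide or either stereocentre.

Step 4
Reactants: 4 {(S)-[3,4-bis(benzyloxy)phenyl][(2R)-oxiran-2-yl]methoxy}triethylsilane; 5 ethynyltrimethylsilane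
Product: 7 (1S,2R)-1-[3,4-bis(benzyloxy)phenyl]-1-(triethylsilyloxy)-5-(trimethylsilyl)pent-4-yn-2-ol, via lithium (trimethylsilyl)acetylide 6 (not isolated)
Conditions: 5, n-BuLi, THF, −78 °C; BF3·OEt2; then 4, −78 °C; H2O quench at −78 °C
Reagents that add atoms: none
Why: Yamaguchi–Hirao alkynylation: the BF3-activated terminal epoxide is opened by the lithium acetylide at the unhindered CH2 carbon (future C4) in an SN2 process that leaves both stereocentres untouched, and the low temperature with a cold quench should prevent silyl migration between the vicinal oxygens.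

Step 5
Reactants: 7 (1S,2R)-1-[3,4-bis(benzyloxy)phenyl]-1-(triethylsilyloxy)-5-(trimethylsilyl)pent-4-yn-2-ol
Product: 8 (1S,2R)-1-[3,4-bis(benzyloxy)phenyl]-2-(tert-butyldimethylsilyloxy)-1-(triethylsilyloxy)-5-(trimethylsilyl)pent-4-yne
Conditions: t-BuMe2SiOTf, 2,6-lutidine, CH2Cl2, −78 °C
Reagents that add atoms: tert-butyldimethylsilyl trifluoromethanesulfonate, CC(C)(C)[Si](C)(C)OS(=O)(=O)C(F)(F)F
Why: Silyl triflate silylation of the hindered secondary C3 hydroxyl under non-nucleophilic base gives the more robust of the two alkyl silyl ethers, so that the C2 and C3 oxygens can later be freed in turn.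

Step 6
Reactants: 8 (1S,2R)-1-[3,4-bis(benzyloxy)phenyl]-2-(tert-butyldimethylsilyloxy)-1-(triethylsilyloxy)-5-(trimethylsilyl)pent-4-yne
Product: 9 (1S,2R)-1-[3,4-bis(benzyloxy)phenyl]-2-(tert-butyldimethylsilyloxy)-1-(triethylsilyloxy)pent-4-yne
Conditions: K2CO3 (0.2 equiv), MeOH, room temperature
Reagents that add atoms: none
Why: Base-catalysed methanolysis cleaves the C(sp)–Si bond selectively, since both oxygen-bound silyl groups are stable to catalytic carbonate in methanol over the short reaction time.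

Step 7
Reactants: 9 (1S,2R)-1-[3,4-bis(benzyloxy)phenyl]-2-(tert-butyldimethylsilyloxy)-1-(triethylsilyloxy)pent-4-yne
Product: 12 (1S,2R)-1-[3,4-bis(benzyloxy)phenyl]-2-(tert-butyldimethylsilyloxy)-1-(triethylsilyloxy)-5-(triisopropylsilyloxy)pent-4-yne, via lithium acetylide 10 (not isolated), via lithium ynolate 11 (not isolated)
Conditions: n-BuLi, THF, −78 °C; LiOOt-Bu [from t-BuOOH and LiN(SiMe3)2, THF, −78 °C], −78 → 0 °C; i-Pr3SiOTf, −78 °C → room temperature
Reagents that add atoms: tert-butyl hydroperoxide, CC(C)(C)OO; triisopropylsilyl trifluoromethanesulfonate, CC(C)[Si](C(C)C)(C(C)C)OS(=O)(=O)C(F)(F)F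
Why: Oxidation of a lithium acetylide to the lithium ynolate by electrophilic oxygen transfer from lithium tert-butyl peroxide followed by O-silylation: the bulky silyl triflate should trap the ambident ynolate on oxygen to give the stable triisopropylsilyl ynol ether, and neither event touches the two carbinol centres.

Step 8
Reactants: 13 3-ethoxycyclobut-2-en-1-one
Product: 14 3-(benzyloxy)cyclobut-2-en-1-one
Conditions: BnOH (5 equiv, neat), PPTS (0.05 equiv), 40 °C, 30 mbar (EtOH distilled off)
Reagents that add atoms: benzyl alcohol, OCc1ccccc1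
Why: Acid-catalysed alkoxy exchange (transetherification) of a vinylogous ester by addition of benzyl alcohol at C3 and loss of ethanol, driven by removal of ethanol under reduced pressure at a temperature well below the electrocyclic opening of the ring.

Step 9
Reactants: 12 (1S,2R)-1-[3,4-bis(benzyloxy)phenyl]-2-(tert-butyldimethylsilyloxy)-1-(triethylsilyloxy)-5-(triisopropylsilyloxy)pent-4-yne; 14 3-(benzyloxy)cyclobut-2-en-1-one
Product: 19 5-(benzyloxy)-2-[(2R,3S)-3-[3,4-bis(benzyloxy)phenyl]-2-(tert-butyldimethylsilyloxy)-3-(triethylsilyloxy)propyl]-3-(triisopropylsilyloxy)phenol, via vinylketene 15 (not isolated), via 4-vinylcyclobutenone 16 (not isolated), via dienylketene 17 (not isolated), via cyclohexa-2,4-dienone 18 (not isolated)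
Conditions: toluene, reflux (110 °C), slow addition of 14 (1.5 equiv)
Reagents that add atoms: none
Why: Danheiser benzannulation: on heating, 14 opens by 4π electrocyclic ring opening to vinylketene 15, whose electrophilic ketene carbon (future C8a) is attacked by the nucleophilic chain-bearing alkyne carbon of ynol ether 12 (future C4a) in a regiospecific [2+2] cycloaddition that also joins the ketene α-carbon (C6) to the siloxy carbon (C5) and gives 16. Cyclobutenone 16 opens in a second 4π electrocyclic step to dienylketene 17, and ring A closes by 6π electrocyclisation between the ketene carbon and the terminal methylene (C8a–C8) to dienone 18, which tautomerises to phenol 19. The closest known reaction type is the thermal benzannulation of cyclobutenones with trialkylsilyloxyalkynes to resorcinol monosilyl ethers. No stereocentre is formed, the sp3 ring carbon of 16 is lost again on ring opening, and the two carbinol centres of the chain take part in no bond change. The step needs regioselectivity in the [2+2] event, secured by the matched polarity of ynol ether and ketene, and survival of three silyl ethers, secured by neutral aprotic thermolysis, while slow addition of 14 keeps the ketene concentration low so that the new O1 phenol is not acylated.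

Step 10
Reactants: 19 5-(benzyloxy)-2-[(2R,3S)-3-[3,4-bis(benzyloxy)phenyl]-2-(tert-butyldimethylsilyloxy)-3-(triethylsilyloxy)propyl]-3-(triisopropylsilyloxy)phenol
Product: 20 5-(benzyloxy)-2-[(2R,3S)-3-[3,4-bis(benzyloxy)phenyl]-2-(tert-butyldimethylsilyloxy)-3-hydroxypropyl]-3-(triisopropylsilyloxy)phenol
Conditions: HF·pyridine, pyridine, THF, 0 °C
Reagents that add atoms: none
Why: Selective desilylation: under buffered HF·pyridine the secondary triethylsilyl ether should be cleaved far faster than the tert-butyldimethylsilyl ether and the aryl triisopropylsilyl ether, and the non-nucleophilic medium avoids solvolysis at the electron-rich benzylic carbon.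

Step 11
Reactants: 20 5-(benzyloxy)-2-[(2R,3S)-3-[3,4-bis(benzyloxy)phenyl]-2-(tert-butyldimethylsilyloxy)-3-hydroxypropyl]-3-(triisopropylsilyloxy)phenol
Product: 22 (2R,3R)-7-(benzyloxy)-2-[3,4-bis(benzyloxy)phenyl]-3-(tert-butyldimethylsilyloxy)-5-(triisopropylsilyloxy)chromane, via oxyphosphonium phenoxide 21 (not isolated)
Conditions: PPh3, DIAD, toluene, 0 °C → room temperature
Reagents that add atoms: none
Why: Intramolecular Mitsunobu etherification: the C2 hydroxyl is activated as oxyphosphonium 21 and displaced by the O1 phenoxide in a 6-exo-tet SN2 closure of ring C, so C2 is inverted from S to R and the anti chain should give the 2,3-cis flavan, with toluene and low temperature chosen to disfavour ionisation of the benzylic oxyphosphonium.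

Step 12
Reactants: 22 (2R,3R)-7-(benzyloxy)-2-[3,4-bis(benzyloxy)phenyl]-3-(tert-butyldimethylsilyloxy)-5-(triisopropylsilyloxy)chromane
Product: 23 (2R,3R)-7-(benzyloxy)-2-[3,4-bis(benzyloxy)phenyl]chromane-3,5-diol
Conditions: Bu4NF (2.5 equiv), THF, 0 °C → room temperature; then H2O
Reagents that add atoms: none
Why: Fluoride-mediated desilylation should cleave both the secondary tert-butyldimethylsilyl ether and the aryl triisopropylsilyl ether without touching the benzyl ethers or the stereocentres.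

Step 13
Reactants: 23 (2R,3R)-7-(benzyloxy)-2-[3,4-bis(benzyloxy)phenyl]chromane-3,5-diol
Product: 24 (2R,3R)-5,7-bis(benzyloxy)-2-[3,4-bis(benzyloxy)phenyl]chroman-3-ol (5,7,3',4'-tetra-O-benzyl-(−)-epicatechin)
Conditions: BnBr (1.1 equiv), K2CO3, DMF, room temperature
Reagents that add atoms: benzyl bromide, BrCc1ccccc1
Why: Williamson etherification: carbonate deprotonates only the C5 phenol, so benzylation should be chemoselective and leave the secondary C3 alcohol free for acylation.

Step 14
Reactants: 25 3,5-dihydroxy-4-methoxybenzoic acid (4-O-methylgallic acid)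
Product: 26 benzyl 3,5-bis(benzyloxy)-4-methoxybenzoate
Conditions: BnBr (3.3 equiv), K2CO3, DMF, 60 °C
Reagents that add atoms: benzyl bromide, BrCc1ccccc1
Why: Williamson etherification of both phenols with concurrent alkylation of the carboxylate should give the fully benzylated ester in one operation.

Step 15
Reactants: 26 benzyl 3,5-bis(benzyloxy)-4-methoxybenzoate
Product: 27 3,5-bis(benzyloxy)-4-methoxybenzoic acid
Conditions: KOH, THF/MeOH/H2O, 60 °C; then aq. HCl
Reagents that add atoms: potassium hydroxide, [K+].[OH-]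
Why: Saponification cleaves the benzyl ester by acyl substitution and leaves the aryl benzyl and methyl ethers intact.

Step 16
Reactants: 27 3,5-bis(benzyloxy)-4-methoxybenzoic acid
Product: 28 3,5-bis(benzyloxy)-4-methoxybenzoyl chloride
Conditions: (COCl)2, DMF (cat.), CH2Cl2, 0 °C → room temperature
Reagents that add atoms: oxalyl chloride, ClC(=O)C(Cl)=O
Why: Acid chloride formation with oxalyl chloride under Vilsmeier-type catalysis by DMF gives the acylating agent, which is freed from volatiles and used crude.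

Step 17
Reactants: 24 (2R,3R)-5,7-bis(benzyloxy)-2-[3,4-bis(benzyloxy)phenyl]chroman-3-ol; 28 3,5-bis(benzyloxy)-4-methoxybenzoyl chloride
Product: 29 (2R,3R)-5,7-bis(benzyloxy)-2-[3,4-bis(benzyloxy)phenyl]chroman-3-yl 3,5-bis(benzyloxy)-4-methoxybenzoate
Conditions: Et3N, DMAP, CH2Cl2, 0 °C → room temperature
Reagents that add atoms: none
Why: DMAP-catalysed acylation (nucleophilic catalysis through the acylpyridinium ion) should esterify the hindered axial C3 alcohol with retention, since no bond to C3 is broken.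

Step 18
Reactants: 29 (2R,3R)-5,7-bis(benzyloxy)-2-[3,4-bis(benzyloxy)phenyl]chroman-3-yl 3,5-bis(benzyloxy)-4-methoxybenzoate
Product: 30 epicatechin 3-O-(4-O-methylgallate)
Conditions: H2 (1 atm), Pd(OH)2/C, THF/MeOH, room temperature
Reagents that add atoms: none
Why: Catalytic hydrogenolysis of the six benzyl ethers under mild conditions should leave the ester, the methyl ether and the benzylic C2–O1 bond of the chroman intact and give the target with both stereocentres unchanged.

**Compound list**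

1 | 3,4-bis(benzyloxy)benzaldehyde | O=Cc1ccc(OCc2ccccc2)c(OCc2ccccc2)c1 | starting material
2 | rac-1-[3,4-bis(benzyloxy)phenyl]prop-2-en-1-ol | C=CC(O)c1ccc(OCc2ccccc2)c(OCc2ccccc2)c1 | intermediate
3 | (S)-[3,4-bis(benzyloxy)phenyl][(2R)-oxiran-2-yl]methanol | C1O[C@H]1[C@@H](O)c1ccc(OCc2ccccc2)c(OCc2ccccc2)c1 | intermediate
4 | {(S)-[3,4-bis(benzyloxy)phenyl][(2R)-oxiran-2-yl]methoxy}triethylsilane | C1O[C@H]1[C@@H](O[Si](CC)(CC)CC)c1ccc(OCc2ccccc2)c(OCc2ccccc2)c1 | intermediate
5 | ethynyltrimethylsilane | C#C[Si](C)(C)C | starting material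
6 | lithium (trimethylsilyl)acetylide | [Li]C#C[Si](C)(C)C | intermediate (not isolated)
7 | (1S,2R)-1-[3,4-bis(benzyloxy)phenyl]-1-(triethylsilyloxy)-5-(trimethylsilyl)pent-4-yn-2-ol | C[Si](C)(C)C#CC[C@@H](O)[C@@H](O[Si](CC)(CC)CC)c1ccc(OCc2ccccc2)c(OCc2ccccc2)c1 | intermediate
8 | (1S,2R)-1-[3,4-bis(benzyloxy)phenyl]-2-(tert-butyldimethylsilyloxy)-1-(triethylsilyloxy)-5-(trimethylsilyl)pent-4-yne | C[Si](C)(C)C#CC[C@@H](O[Si](C)(C)C(C)(C)C)[C@@H](O[Si](CC)(CC)CC)c1ccc(OCc2ccccc2)c(OCc2ccccc2)c1 | intermediate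
9 | (1S,2R)-1-[3,4-bis(benzyloxy)phenyl]-2-(tert-butyldimethylsilyloxy)-1-(triethylsilyloxy)pent-4-yne | C#CC[C@@H](O[Si](C)(C)C(C)(C)C)[C@@H](O[Si](CC)(CC)CC)c1ccc(OCc2ccccc2)c(OCc2ccccc2)c1 | intermediate
10 | lithium acetylide of 9 | [Li]C#CC[C@@H](O[Si](C)(C)C(C)(C)C)[C@@H](O[Si](CC)(CC)CC)c1ccc(OCc2ccccc2)c(OCc2ccccc2)c1 | intermediate (not isolated)
11 | lithium ynolate, lithium (4R,5S)-5-[3,4-bis(benzyloxy)phenyl]-4-(tert-butyldimethylsilyloxy)-5-(triethylsilyloxy)pent-1-yn-1-olate | [Li]OC#CC[C@@H](O[Si](C)(C)C(C)(C)C)[C@@H](O[Si](CC)(CC)CC)c1ccc(OCc2ccccc2)c(OCc2ccccc2)c1 | intermediate (not isolated)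
12 | (1S,2R)-1-[3,4-bis(benzyloxy)phenyl]-2-(tert-butyldimethylsilyloxy)-1-(triethylsilyloxy)-5-(triisopropylsilyloxy)pent-4-yne (anti siloxyalkyne) | CC(C)[Si](OC#CC[C@@H](O[Si](C)(C)C(C)(C)C)[C@@H](O[Si](CC)(CC)CC)c1ccc(OCc2ccccc2)c(OCc2ccccc2)c1)(C(C)C)C(C)C | intermediate
13 | 3-ethoxycyclobut-2-en-1-one | CCOC1=CC(=O)C1 | starting material
14 | 3-(benzyloxy)cyclobut-2-en-1-one | O=C1C=C(OCc2ccccc2)C1 | intermediate
15 | 3-(benzyloxy)buta-1,3-dien-1-one (vinylketene) | O=C=CC(=C)OCc1ccccc1 | intermediate (not isolated)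
16 | 4-[1-(benzyloxy)ethenyl]-2-[(2R,3S)-3-[3,4-bis(benzyloxy)phenyl]-2-(tert-butyldimethylsilyloxy)-3-(triethylsilyloxy)propyl]-3-(triisopropylsilyloxy)cyclobut-2-en-1-one (both epimers at the ring sp3 carbon) | O=C1C(C[C@@H](O[Si](C)(C)C(C)(C)C)[C@@H](O[Si](CC)(CC)CC)c2ccc(OCc3ccccc3)c(OCc3ccccc3)c2)=C(O[Si](C(C)C)(C(C)C)C(C)C)C1C(=C)OCc1ccccc1 | intermediate (not isolated)
17 | dienylketene, 5-(benzyloxy)-2-[(2R,3S)-3-[3,4-bis(benzyloxy)phenyl]-2-(tert-butyldimethylsilyloxy)-3-(triethylsilyloxy)propyl]-3-(triisopropylsilyloxy)hexa-1,3,5-trien-1-one | O=C=C(C[C@@H](O[Si](C)(C)C(C)(C)C)[C@@H](O[Si](CC)(CC)CC)c1ccc(OCc2ccccc2)c(OCc2ccccc2)c1)C(O[Si](C(C)C)(C(C)C)C(C)C)=CC(=C)OCc1ccccc1 | intermediate (not isolated)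
18 | 5-(benzyloxy)-2-[(2R,3S)-3-[3,4-bis(benzyloxy)phenyl]-2-(tert-butyldimethylsilyloxy)-3-(triethylsilyloxy)propyl]-3-(triisopropylsilyloxy)cyclohexa-2,4-dien-1-one | O=C1CC(OCc2ccccc2)=CC(O[Si](C(C)C)(C(C)C)C(C)C)=C1C[C@@H](O[Si](C)(C)C(C)(C)C)[C@@H](O[Si](CC)(CC)CC)c1ccc(OCc2ccccc2)c(OCc2ccccc2)c1 | intermediate (not isolated)
19 | 5-(benzyloxy)-2-[(2R,3S)-3-[3,4-bis(benzyloxy)phenyl]-2-(tert-butyldimethylsilyloxy)-3-(triethylsilyloxy)propyl]-3-(triisopropylsilyloxy)phenol (ring A phenol, anti chain) | Oc1cc(OCc2ccccc2)cc(O[Si](C(C)C)(C(C)C)C(C)C)c1C[C@@H](O[Si](C)(C)C(C)(C)C)[C@@H](O[Si](CC)(CC)CC)c1ccc(OCc2ccccc2)c(OCc2ccccc2)c1 | intermediate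
20 | 5-(benzyloxy)-2-[(2R,3S)-3-[3,4-bis(benzyloxy)phenyl]-2-(tert-butyldimethylsilyloxy)-3-hydroxypropyl]-3-(triisopropylsilyloxy)phenol | Oc1cc(OCc2ccccc2)cc(O[Si](C(C)C)(C(C)C)C(C)C)c1C[C@@H](O[Si](C)(C)C(C)(C)C)[C@@H](O)c1ccc(OCc2ccccc2)c(OCc2ccccc2)c1 | intermediate
21 | oxyphosphonium phenoxide (C2–O–PPh3 cation, O1 phenoxide) | [O-]c1cc(OCc2ccccc2)cc(O[Si](C(C)C)(C(C)C)C(C)C)c1C[C@@H](O[Si](C)(C)C(C)(C)C)[C@@H](O[P+](c1ccccc1)(c1ccccc1)c1ccccc1)c1ccc(OCc2ccccc2)c(OCc2ccccc2)c1 | intermediate (not isolated)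
22 | (2R,3R)-7-(benzyloxy)-2-[3,4-bis(benzyloxy)phenyl]-3-(tert-butyldimethylsilyloxy)-5-(triisopropylsilyloxy)chromane | CC(C)(C)[Si](C)(C)O[C@@H]1Cc2c(O[Si](C(C)C)(C(C)C)C(C)C)cc(OCc3ccccc3)cc2O[C@@H]1c1ccc(OCc2ccccc2)c(OCc2ccccc2)c1 | intermediate
23 | (2R,3R)-7-(benzyloxy)-2-[3,4-bis(benzyloxy)phenyl]chromane-3,5-diol | O[C@@H]1Cc2c(O)cc(OCc3ccccc3)cc2O[C@@H]1c1ccc(OCc2ccccc2)c(OCc2ccccc2)c1 | intermediate
24 | (2R,3R)-5,7-bis(benzyloxy)-2-[3,4-bis(benzyloxy)phenyl]chroman-3-ol | O[C@@H]1Cc2c(OCc3ccccc3)cc(OCc3ccccc3)cc2O[C@@H]1c1ccc(OCc2ccccc2)c(OCc2ccccc2)c1 | intermediate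
25 | 3,5-dihydroxy-4-methoxybenzoic acid (4-O-methylgallic acid) | COc1c(O)cc(C(=O)O)cc1O | starting material
26 | benzyl 3,5-bis(benzyloxy)-4-methoxybenzoate | COc1c(OCc2ccccc2)cc(C(=O)OCc2ccccc2)cc1OCc1ccccc1 | intermediate
27 | 3,5-bis(benzyloxy)-4-methoxybenzoic acid | COc1c(OCc2ccccc2)cc(C(=O)O)cc1OCc1ccccc1 | intermediate
28 | 3,5-bis(benzyloxy)-4-methoxybenzoyl chloride | COc1c(OCc2ccccc2)cc(C(Cl)=O)cc1OCc1ccccc1 | intermediate
29 | (2R,3R)-5,7-bis(benzyloxy)-2-[3,4-bis(benzyloxy)phenyl]chroman-3-yl 3,5-bis(benzyloxy)-4-methoxybenzoate | COc1c(OCc2ccccc2)cc(C(=O)O[C@@H]2Cc3c(OCc4ccccc4)cc(OCc4ccccc4)cc3O[C@@H]2c2ccc(OCc3ccccc3)c(OCc3ccccc3)c2)cc1OCc1ccccc1 | intermediate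
30 | epicatechin 3-O-(4-O-methylgallate), (2R,3R) | COc1c(O)cc(C(=O)O[C@@H]2Cc3c(O)cc(O)cc3O[C@@H]2c2ccc(O)c(O)c2)cc1O | target

**Step count**

Total: 18 steps. Longest linear sequence: 14 steps (steps 1–7, 9–13, 17 and 18, from aldehyde 1).

**Steps most likely to fail**

1. Step 9 (benzannulation). The vinylogous-ester cyclobutenone may open only sluggishly, so that at the temperature required the siloxyalkyne is consumed by decomposition, or the newly formed phenol is acylated by excess ketene. The fallback sets out from 12 and comes back at 19, and generates the same vinylketene without heat by 1,4-dehydrochlorination. Phosphine-catalysed oxa-Michael addition of benzyl alcohol to ethyl but-2-ynoate (PMe3 cat., CH2Cl2) should give ethyl (E)-3-(benzyloxy)but-2-enoate F1. Saponification (LiOH, THF/H2O) gives (E)-3-(benzyloxy)but-2-enoic acid F2, and oxalyl chloride with catalytic DMF gives (E)-3-(benzyloxy)but-2-enoyl chloride F3. Slow addition of F3 to 12 and Et3N in CH2Cl2 at room temperature removes HCl across the acyl and γ-methyl positions and forms vinylketene 15 in low stationary concentration. Its [2+2] cycloaddition to 12 gives 16, and brief warming in toluene (80 °C) carries 16 through 17 and 18 to 19.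

2. Step 11 (Mitsunobu closure). Ionisation of the oxyphosphonium at the benzylic carbon, which carries a para-benzyloxy donor, would erode the inversion at C2, and elimination toward the C3 silyl enol ether may compete. The fallback sets out from 19 and comes back at 23, replacing steps 10–12 by anchimerically controlled activation of the free diol. Bu4NF (THF, 0 °C) removes all three silyl groups to give (1S,2R)-1-[3,4-bis(benzyloxy)phenyl]-3-[4-(benzyloxy)-2,6-dihydroxyphenyl]propane-1,2-diol F4. Its two phenols flank the chain and are equivalent, so either one closes to the same flavan. HC(OEt)3 and PPTS in 1,2-dichloroethane (60 °C) convert the anti diol into the cyclic ethyl orthoformate F5 (2-ethoxy-1,3-dioxolane, 4R,5S). On acid-induced loss of ethoxide the C3 oxygen keeps the benzylic carbon covalently bound, so a free cation is not formed, and a neighbouring phenol opens the activated dioxolane at C2 from the rear. This should give (2R,3R)-7-(benzyloxy)-2-[3,4-bis(benzyloxy)phenyl]-5-hydroxychroman-3-yl formate F6. Methanolysis (K2CO3, MeOH, 0 °C) removes the formate and gives 23.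

3. Step 8 (transetherification). The strained vinylogous ester may be cleaved by the alcohol to acetoacetate-type esters, or may open thermally, faster than it exchanges its alkoxy group. The fallback sets out from 13 and comes back at 14. Hydrolysis with cold dilute aqueous HCl gives cyclobutane-1,3-dione F7, and its acidic enol is O-benzylated under Mitsunobu conditions (BnOH, PPh3, DIAD, THF, 0 °C) to give 14.

**Further compounds**

F1 | step 9 | ethyl (E)-3-(benzyloxy)but-2-enoate | CCOC(=O)/C=C(\C)OCc1ccccc1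
F2 | step 9 | (E)-3-(benzyloxy)but-2-enoic acid | OC(=O)/C=C(\C)OCc1ccccc1
F3 | step 9 | (E)-3-(benzyloxy)but-2-enoyl chloride | ClC(=O)/C=C(\C)OCc1ccccc1
F4 | step 11 | (1S,2R)-1-[3,4-bis(benzyloxy)phenyl]-3-[4-(benzyloxy)-2,6-dihydroxyphenyl]propane-1,2-diol | Oc1cc(OCc2ccccc2)cc(O)c1C[C@@H](O)[C@@H](O)c1ccc(OCc2ccccc2)c(OCc2ccccc2)c1
F5 | step 11 | 5-(benzyloxy)-2-{[(4R,5S)-5-[3,4-bis(benzyloxy)phenyl]-2-ethoxy-1,3-dioxolan-4-yl]methyl}benzene-1,3-diol | CCOC1O[C@H](Cc2c(O)cc(OCc3ccccc3)cc2O)[C@@H](O1)c1ccc(OCc2ccccc2)c(OCc2ccccc2)c1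
F6 | step 11 | (2R,3R)-7-(benzyloxy)-2-[3,4-bis(benzyloxy)phenyl]-5-hydroxychroman-3-yl formate | O=CO[C@@H]1Cc2c(O)cc(OCc3ccccc3)cc2O[C@@H]1c1ccc(OCc2ccccc2)c(OCc2ccccc2)c1
F7 | step 8 | cyclobutane-1,3-dione | O=C1CC(=O)C1
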